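The constants of the isomer steps say where the product comes to rest, and the gas constants say how soon it can get there, so I reckon those two and hold each setting against them.

    2 coupling partner → homo dimer (k1 = 1.77 M⁻¹ min⁻¹, Ea1 = 67.0 kJ mol⁻¹)
    intermediate ⇌ target (K2 = 1.4, k2 = 0.0723 min⁻¹, Ea2 = 102 kJ mol⁻¹, ΔH2 = −14.0 kJ mol⁻¹)
    gas ⇌ coupling partner, rate k3*(csat - [coupling partner]) (k3 = 0.576 min⁻¹, csat = 9.8 mM)
    intermediate ⇌ isomer of the product A (K4 = 2.86, k4 = 0.0288 min⁻¹, Ea4 = 123 kJ mol⁻¹, ΔH4 = −6.00 kJ mol⁻¹)
    substrate + coupling partner → intermediate + released group (k5 = 34.7 M⁻¹ min⁻¹, Ea5 = 57.0 kJ mol⁻¹)
    target ⇌ isomer of the product B (K6 = 0.610, k6 = 0.0184 min⁻¹, Ea6 = 118 kJ mol⁻¹, ΔH6 = −65.0 kJ mol⁻¹)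
    (constants at 90 °C)

common to all: substrate 0.10 M; gas 9.8 mM (held); time 40 min

| charge | temperature |
|---|---|
| larch | 140 °C |
| cedar | 115 °C |
| elm | 90 °C |

- a doubled species enters its step squared and goes two at a time
- at the start none of coupling partner is dissolved
- the list of constants is for 90 °C, to be carried to other temperatures by the activation energies and enthalpies

* the flask with the highest amount of target, in percent of the substrate charged ("all alike" if they lie within 1.5 percentage points) (larch / cedar / elm / all alike)
* final target, as a percentage of the substrate charged, in larch
* final target, as a percentage of the substrate charged, in cedar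
* final target, as a percentage of the substrate charged, in elm

Counting intermediate as one at equilibrium in elm, target counts 1.4, isomer of the product A 2.86 and isomer of the product B 0.854, which gives target 22.9%; this figure, target's count divided by the sum of the counts, is what I call the resting share s, the value of thermodynamic control.

Temperature comes first. Carried to larch, the counts become 0.799 for target, 2.25 for isomer of the product A and 0.0360 for isomer of the product B, so s falls to 19.6%. Step 4 speeds up 140-fold, which takes its relaxation half-life from 17.8 min in elm to near 0.129 min, so I expect larch to stand on its s, and cedar, whose temperature lies between, to stand between the two shares.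

Next comes the charge. Partner enters at no more than about 5.64 mM min⁻¹, its rate while none is dissolved, so the substrate of elm needs at least 17.7 min, which is a floor and not a finishing time. At the start, a dissolved partner meets substrate at 3.47 min⁻¹ and, even at saturation, other partner at 0.0347 min⁻¹. Heat favours the dimer by 1.49, and the comparison drifts towards it as substrate falls, but by then hardly any substrate is left to lose.

Time comes last. Elm has at most 22.3 min after that floor, which is 1.25 relaxation half-lives of step 4. Intermediate and target relax in 5.59 min, sooner than either isomer step, and their own equilibrium gives target 58.3% of what the pair holds, a share of the pair and not of the charge. So I put elm above s, which is kinetic control, and a longer run should bring it down towards s.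

The forecast names elm, with 19.6% in larch, 22% in cedar and 33% in elm, on the ground that “the slow isomerisation leaves the target near its kinetic maximum”.

The simulation gives 19.6% in larch, 22.1% in cedar and 33.7% in elm, the highest of the flasks. Left until 400 min, elm reads 22.9%, level with its s of 22.9%. Larch's 19.6% matches the 19.6% reckoned from its constants.

Take a flask like elm with 0.17 M of substrate: no equilibrium constant contains the charge, so s stays 22.9%, and the floor of feeding rises to about 30.1 min, leaving at most 9.88 min, so I place it above s. It gives 31.4%, with 3.7% of its substrate still there.

The numbers are invented; the result is computed.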